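**Plan**

Numbering: ring A C1 (=CH2), C2, C3=C4, C5 (CMe2), C6; C7 carbinol; C8=C9 (methyl on C9); ring B C10–C15, with C13 the tertiary carbinol and C14 the CHBr.
The retrosynthesis cuts C7–C8 first (alkenyl iodide plus aldehyde), then C1–C2 and C5–C6 together. Ring A is a cyclohexene whose C3=C4 alkene lies across the ring from the C1–C6 bond, with the methylidene on C1 and C7 on C6, so it unravels to a C2–C5 diene and an allenoate carrying C1, C6 and C7.
Forward, ring A is closed first by a [4+2] union of a 2-silyloxydiene with ethyl buta-2,3-dienoate; the enol silane becomes the C3=C4 alkene and the ester the C7 aldehyde. Ring B is taken intact from (S)-limonene and joined last through C7–C8.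
Stereochemistry: C6 from the chiral boron Lewis acid; C7 by Felkin–Anh addition; C10 from limonene; C13 from trans-diaxial epoxide opening; C14 by SN2 inversion of a cyclic sulfate; C8=C9 (E) from a boron-Wittig olefination.

Key step: step 2

Assumption: the (S)-configured catalyst is taken to expose the face of the bound allenoate that leads to (1R)-5, by analogy with its acrylate cycloadditions; if the sense proves opposite, the catalyst from (R)-diphenylprolinol is used and nothing else changes.

**Route**

Step 1
Reactants: 1 4-methylpent-3-en-2-one (mesityl oxide)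
Product: 3 triisopropyl[(4-methylpenta-1,3-dien-2-yl)oxy]silane, via lithium dienolate 2 (not isolated)
Conditions: LiN(iPr)2, THF, −78 °C; then iPr3SiOTf, −78 → 0 °C
Reagents that add atoms: triisopropylsilyl trifluoromethanesulfonate, CC(C)[Si](C(C)C)(C(C)C)OS(=O)(=O)C(F)(F)F
Why: Kinetic deprotonation at −78 °C removes a proton of the acetyl methyl group to give the cross-conjugated dienolate, which the silyl triflate traps on oxygen (kinetic enolate O-silylation), and the bulky silyl group is chosen so that the enol ether survives the strong Lewis acid of step 2.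

Step 2
Reactants: 3 triisopropyl[(4-methylpenta-1,3-dien-2-yl)oxy]silane; 4 ethyl buta-2,3-dienoate
Product: 5 ethyl (1R)-2,2-dimethyl-6-methylidene-4-[(triisopropylsilyl)oxy]cyclohex-3-ene-1-carboxylate
Conditions: (S)-B-(2-methylphenyl)oxazaborolidine from (S)-α,α-diphenylprolinol (20 mol %), Tf2NH (18 mol %), CH2Cl2, −78 → −20 °C
Reagents that add atoms: none
Why: Proposed new method: the cationic boron Lewis acid binds the ester carbonyl of 4 and activates its ester-conjugated C=C bond, so the nucleophilic CH2 terminus of the silyl enol ether (C2) attacks the central allene carbon (C1) and the dimethylated terminus (C5) then bonds to the ester α-carbon (C6), either in one asynchronous [4+2] event or as a Mukaiyama–Michael addition followed by collapse of the boron dienolate onto the silyloxyallyl cation. The closest known reaction types are oxazaborolidinium-catalysed Diels–Alder reactions of 2-silyloxydienes with acrylates and Lewis acid promoted Diels–Alder reactions of allenoates at their conjugated double bond, whereas the combination with a terminally dimethylated diene is untested. Ring A closes as a six-membered carbocycle in the [4+2] mode (in the stepwise limit a 6-endo-trig Michael closure at C5), which leaves the distal allene bond as the C1 methylidene and the enol silane at C3=C4. The only new stereocentre, C6, is controlled by the catalyst, whose aryl groups shield one face of the coordinated dienophile so that C5 adds to the open face. The step needs para regiochemistry (silyloxy group 1,4 to the ester) and reaction at the conjugated rather than the distal allene bond, and both follow from the matched polarity of the enol ether terminus and the ester-activated central carbon, while the triisopropylsilyl group is there to suppress silyl transfer and protodesilylation that would stop the sequence at the open-chain Michael adduct.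

Step 3
Reactants: 5 ethyl (1R)-2,2-dimethyl-6-methylidene-4-[(triisopropylsilyl)oxy]cyclohex-3-ene-1-carboxylate
Product: 6 ethyl (1R)-2,2-dimethyl-6-methylidene-4-[(trifluoromethanesulfonyl)oxy]cyclohex-3-ene-1-carboxylate
Conditions: CsF, PhNTf2, DME, 23 °C
Reagents that add atoms: N-phenylbis(trifluoromethanesulfonimide), O=S(=O)(N(c1ccccc1)S(=O)(=O)C(F)(F)F)C(F)(F)F
Why: Fluoride cleaves the Si–O bond and the regiodefined caesium enolate should be triflated on oxygen faster than it can equilibrate (silyl enol ether to enol triflate exchange), so the C3=C4 position is kept and the ester α-centre C6 is not disturbed under these aprotic conditions.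

Step 4
Reactants: 6 ethyl (1R)-2,2-dimethyl-6-methylidene-4-[(trifluoromethanesulfonyl)oxy]cyclohex-3-ene-1-carboxylate
Product: 7 ethyl (1R)-2,2-dimethyl-6-methylidenecyclohex-3-ene-1-carboxylate
Conditions: Pd(OAc)2 (5 mol %), PPh3 (10 mol %), HCO2H, Bu3N, DMF, 60 °C
Reagents that add atoms: none
Why: Zerovalent palladium formed from Pd(OAc)2 and PPh3 inserts into the C–OTf bond and formate delivers hydride, giving the C3=C4 alkene after reductive elimination (palladium-catalysed formate reduction of an enol triflate) under conditions mild enough to leave the skipped methylidene, the ester and C6 alone.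

Step 5
Reactants: 7 ethyl (1R)-2,2-dimethyl-6-methylidenecyclohex-3-ene-1-carboxylate
Product: 8 (1R)-2,2-dimethyl-6-methylidenecyclohex-3-ene-1-carbaldehyde
Conditions: iBu2AlH (1.05 equiv), CH2Cl2, −78 °C; MeOH, then aq. potassium sodium tartrate
Reagents that add atoms: none
Why: At −78 °C one equivalent of hydride adds once to the hindered ester and the aluminium hemiacetal should persist until the cold quench (partial reduction of an ester to the aldehyde), so the epimerisable, deconjugated C6 centre meets neither base nor heat and 8 is used at once.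

Step 6
Reactants: 9 (S)-(−)-limonene
Product: 11 (1R,2R,4S)-1-methyl-4-(prop-1-en-2-yl)cyclohexane-1,2-diol, via (4S)-limonene 1,2-oxide 10 (not isolated)
Conditions: mCPBA (1.0 equiv), CH2Cl2, 0 °C; then THF, 1 M aq. H2SO4, 0 → 23 °C
Reagents that add atoms: 3-chloroperoxybenzoic acid, O=C(OO)c1cccc(Cl)c1; water, O
Why: The peracid epoxidises the more electron-rich trisubstituted ring alkene in preference to the isopropenyl group, and acid-catalysed hydrolysis opens both epoxide diastereomers trans-diaxially (Fürst–Plattner rule) so that they converge on the one anti-diol, with the tertiary C13 hydroxyl cis and the secondary C14 hydroxyl trans to the C10 substituent.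

Step 7
Reactants: 11 (1R,2R,4S)-1-methyl-4-(prop-1-en-2-yl)cyclohexane-1,2-diol
Product: 12 (3aR,6S,7aR)-3a-methyl-6-(prop-1-en-2-yl)hexahydro-1,3,2-benzodioxathiole 2-oxide (cyclic sulfite of 11, both sulfur epimers)
Conditions: SOCl2, Et3N, CH2Cl2, 0 °C
Reagents that add atoms: thionyl chloride, O=S(Cl)Cl
Why: Thionyl chloride and amine base convert the vicinal diol into the five-membered cyclic sulfite (cyclic sulfite formation), which ties up the tertiary C13 oxygen so that it can later neither act as a neighbouring group nor close an epoxide.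

Step 8
Reactants: 12 cyclic sulfite of 11
Product: 13 1-[(3aR,6S,7aR)-3a-methyl-2,2-dioxohexahydro-1,3,2-benzodioxathiol-6-yl]ethan-1-one (cyclic sulfate methyl ketone)
Conditions: RuCl3·xH2O (2 mol %), NaIO4 (4.5 equiv), MeCN/EtOAc/H2O, 0 → 23 °C
Reagents that add atoms: sodium periodate, [Na+].[O-]I(=O)(=O)=O
Why: RuO4 generated in situ oxidises the sulfite to the cyclic sulfate and in the same operation cleaves the 1,1-disubstituted alkene to the methyl ketone (cyclic sulfate synthesis combined with oxidative alkene cleavage), two fast and well-known reactions of this oxidant that should leave the ring stereocentres, including the ketone α-centre C10 in this short near-neutral treatment, untouched.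

Step 9
Reactants: 13 cyclic sulfate methyl ketone
Product: 15 1-[(1S,3S,4R)-3-bromo-4-hydroxy-4-methylcyclohexyl]ethan-1-one, via lithium alkyl sulfate 14 (not isolated)
Conditions: LiBr, THF, 23 → 45 °C; then cat. H2SO4, H2O (2 equiv), THF, 23 °C
Reagents that add atoms: lithium bromide, [Li+].[Br-]
Why: Bromide opens the cyclic sulfate by SN2 attack at the secondary carbon C14 rather than the tertiary C13 and inverts C14, so that bromine ends up cis to the C13 oxygen and equatorial once the ring relaxes, and the alkyl sulfate is then hydrolysed under acid catalysis with S–O cleavage and retention at C13 (nucleophilic opening and hydrolysis of a cyclic sulfate).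

Step 10
Reactants: 15 1-[(1S,3S,4R)-3-bromo-4-hydroxy-4-methylcyclohexyl]ethan-1-one
Product: 16 (1R,2S,4S)-2-bromo-1-methyl-4-[(1E)-1-(4,4,5,5-tetramethyl-1,3,2-dioxaborolan-2-yl)prop-1-en-2-yl]cyclohexan-1-ol
Conditions: CH2(Bpin)2 (2.5 equiv), lithium 2,2,6,6-tetramethylpiperidide (2.4 equiv), THF, 0 °C; then 15, −78 → 0 °C
Reagents that add atoms: bis(4,4,5,5-tetramethyl-1,3,2-dioxaborolan-2-yl)methane, CC1(C)OB(CB2OC(C)(C)C(C)(C)O2)OC1(C)C
Why: The lithiated geminal bis(boronate) adds to the methyl ketone and the resulting alkoxide eliminates one boryl group in a syn fashion (boron-Wittig olefination), which should place the remaining boron trans to the bulkier cyclohexyl substituent and so give the (E)-alkenyl boronate that supplies C8, the first equivalent of base being taken up by the free tertiary hydroxyl.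

Step 11
Reactants: 16 (E)-alkenyl pinacol boronate
Product: 17 (1R,2S,4S)-2-bromo-4-[(1E)-1-iodoprop-1-en-2-yl]-1-methylcyclohexan-1-ol
Conditions: 3 M aq. NaOH, THF, 0 °C; then I2
Reagents that add atoms: iodine, II
Why: Hydroxide forms the boronate complex and iodine replaces boron on the alkene with retention of geometry (iododeboronation of an alkenyl boronate), while the cis-bromohydrin, which cannot close to an epoxide, should tolerate the cold base.

Step 12
Reactants: 8 (1R)-2,2-dimethyl-6-methylidenecyclohex-3-ene-1-carbaldehyde; 17 (1R,2S,4S)-2-bromo-4-[(1E)-1-iodoprop-1-en-2-yl]-1-methylcyclohexan-1-ol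
Product: 18 (1R,2S,4S)-2-bromo-4-[(2E,4R)-4-hydroxy-4-[(1R)-2,2-dimethyl-6-methylidenecyclohex-3-en-1-yl]but-2-en-2-yl]-1-methylcyclohexan-1-ol (CNP0362245.1)
Conditions: 8 (1.3 equiv), CrCl2 (4 equiv), NiCl2 (2 mol %), DMSO, 23 °C
Reagents that add atoms: none
Why: Zerovalent nickel inserts into the C–I bond and transmetalation gives an alkenylchromium species with retained (E) geometry that adds chemoselectively to the aldehyde under near-neutral conditions sparing the secondary bromide, the free tertiary alcohol and the C6 centre (Nozaki–Hiyama–Kishi reaction), the new C7 centre arising by Felkin–Anh attack anti to the quaternary C5 to give the (7R) alcohol.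

**Compound list**

1 | 4-methylpent-3-en-2-one (mesityl oxide) | CC(C)=CC(C)=O | starting material
2 | lithium 4-methylpenta-1,3-dien-2-olate | [Li+].[O-]C(=C)C=C(C)C | intermediate
3 | triisopropyl[(4-methylpenta-1,3-dien-2-yl)oxy]silane | C=C(O[Si](C(C)C)(C(C)C)C(C)C)C=C(C)C | intermediate
4 | ethyl buta-2,3-dienoate | C=C=CC(=O)OCC | starting material
5 | ethyl (1R)-2,2-dimethyl-6-methylidene-4-[(triisopropylsilyl)oxy]cyclohex-3-ene-1-carboxylate | C=C1CC(O[Si](C(C)C)(C(C)C)C(C)C)=CC(C)(C)[C@@H]1C(=O)OCC | intermediate
6 | ethyl (1R)-2,2-dimethyl-6-methylidene-4-[(trifluoromethanesulfonyl)oxy]cyclohex-3-ene-1-carboxylate | C=C1CC(OS(=O)(=O)C(F)(F)F)=CC(C)(C)[C@@H]1C(=O)OCC | intermediate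
7 | ethyl (1R)-2,2-dimethyl-6-methylidenecyclohex-3-ene-1-carboxylate | C=C1CC=CC(C)(C)[C@@H]1C(=O)OCC | intermediate
8 | (1R)-2,2-dimethyl-6-methylidenecyclohex-3-ene-1-carbaldehyde | C=C1CC=CC(C)(C)[C@@H]1C=O | intermediate
9 | (S)-(−)-limonene, (4S)-1-methyl-4-(prop-1-en-2-yl)cyclohex-1-ene | C=C(C)[C@H]1CCC(C)=CC1 | starting material
10 | (4S)-limonene 1,2-oxide, (4S)-1-methyl-4-(prop-1-en-2-yl)-7-oxabicyclo[4.1.0]heptane, both epoxide diastereomers | C=C(C)[C@H]1CCC2(C)OC2C1 | intermediate
11 | (1R,2R,4S)-1-methyl-4-(prop-1-en-2-yl)cyclohexane-1,2-diol | C=C(C)[C@H]1CC[C@@](C)(O)[C@H](O)C1 | intermediate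
12 | (3aR,6S,7aR)-3a-methyl-6-(prop-1-en-2-yl)hexahydro-1,3,2-benzodioxathiole 2-oxide, both sulfur epimers | C=C(C)[C@H]1CC[C@@]2(C)OS(=O)O[C@@H]2C1 | intermediate
13 | 1-[(3aR,6S,7aR)-3a-methyl-2,2-dioxohexahydro-1,3,2-benzodioxathiol-6-yl]ethan-1-one | CC(=O)[C@H]1CC[C@@]2(C)OS(=O)(=O)O[C@@H]2C1 | intermediate
14 | lithium (1R,2S,4S)-4-acetyl-2-bromo-1-methylcyclohexyl sulfate | CC(=O)[C@H]1CC[C@@](C)(OS(=O)(=O)[O-])[C@@H](Br)C1.[Li+] | intermediate
15 | 1-[(1S,3S,4R)-3-bromo-4-hydroxy-4-methylcyclohexyl]ethan-1-one | CC(=O)[C@H]1CC[C@@](C)(O)[C@@H](Br)C1 | intermediate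
16 | (1R,2S,4S)-2-bromo-1-methyl-4-[(1E)-1-(4,4,5,5-tetramethyl-1,3,2-dioxaborolan-2-yl)prop-1-en-2-yl]cyclohexan-1-ol | CC1(C)OB(/C=C(\C)[C@H]2CC[C@@](C)(O)[C@@H](Br)C2)OC1(C)C | intermediate
17 | (1R,2S,4S)-2-bromo-4-[(1E)-1-iodoprop-1-en-2-yl]-1-methylcyclohexan-1-ol | I/C=C(\C)[C@H]1CC[C@@](C)(O)[C@@H](Br)C1 | intermediate
18 | (1R,2S,4S)-2-bromo-4-[(2E,4R)-4-hydroxy-4-[(1R)-2,2-dimethyl-6-methylidenecyclohex-3-en-1-yl]but-2-en-2-yl]-1-methylcyclohexan-1-ol | C=C1CC=CC(C)(C)[C@@H]1[C@H](O)/C=C(\C)[C@H]1CC[C@@](C)(O)[C@@H](Br)C1 | target

**Step count and risks**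

Total step count: 12. Longest linear sequence: 7 steps (steps 6 to 12, from (S)-limonene); the ring A branch is 5 steps (1 to 5) before the union.

Steps most likely to fail:

1. Step 2 (new method). The silyl group may be lost by silyl transfer or protodesilylation before the second bond forms, which would end the sequence at an open-chain Michael adduct, or the catalyst may discriminate the two faces of the allenoate poorly. The fallback sets out from 3 and 4 and rejoins at 8, giving up catalyst control. The achiral aluminium Lewis acid conditions established for cycloadditions of hindered 2-silyloxydienes (Me2AlCl, CH2Cl2, −78 → −20 °C) should give the racemic silyl enol ether ester F1. This passes through the conditions of steps 3 and 4 as the racemic enol triflate F2 and the racemic diene ester F3. iBu2AlH (2.5 equiv, −78 → 0 °C) reduces F3 to the racemic primary alcohol F4. Lipase-catalysed acetylation (Burkholderia cepacia lipase, vinyl acetate) then separates the enantiomers as the (R)-alcohol F5 and the (S)-acetate F6; should the enzyme prefer the other enantiomer, F5 is released from its acetate with K2CO3/MeOH. Dess–Martin periodinane with NaHCO3 oxidises F5 to aldehyde 8.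

2. Step 9. The ring-fused sulfate holds the cyclohexane in the chair in which the C10 acetyl group is axial and lies over the trajectory of bromide towards C14, so substitution may be outrun by elimination or by C–O ionisation at C13. The fallback sets out from 13 and rejoins at 15, using the fact that C10 is α to the ketone and can be moved reversibly. Acid-catalysed equilibration (TsOH, CH2Cl2) should convert 13 into the C10-epimeric cyclic sulfate F7, in which the acetyl group is equatorial and the path to C14 is clear. LiBr and then H2SO4/H2O, as in step 9, should give the C10-epimeric bromohydrin ketone F9 by way of the C10-epimeric lithium alkyl sulfate F8. A final base-mediated equilibration (K2CO3, MeOH, 23 °C) returns C10 to its equatorial, thermodynamically preferred configuration, which is 15.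

3. Step 12. The facial bias at C7 may be too small, since alkenylchromium additions to α-branched aldehydes do not always follow the Felkin–Anh preference strongly. The fallback sets out from crude 18 and returns to 18, moving C7 from substrate to reagent control. The unseparated mixture of 18 and its (7S)-epimer F10 is oxidised (Dess–Martin periodinane, NaHCO3, CH2Cl2) to the single enone F11. A Corey–Bakshi–Shibata reduction (2-methyl-CBS-oxazaborolidine as the enantiomer that leads to 18, catecholborane, toluene, −78 °C), in which ring A is expected to act as the large ketone substituent, then sets the (7R) carbinol.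

Further compounds
F1 | step 2 | racemic ethyl 2,2-dimethyl-6-methylidene-4-[(triisopropylsilyl)oxy]cyclohex-3-ene-1-carboxylate | C=C1CC(O[Si](C(C)C)(C(C)C)C(C)C)=CC(C)(C)C1C(=O)OCC
F2 | step 2 | racemic ethyl 2,2-dimethyl-6-methylidene-4-[(trifluoromethanesulfonyl)oxy]cyclohex-3-ene-1-carboxylate | C=C1CC(OS(=O)(=O)C(F)(F)F)=CC(C)(C)C1C(=O)OCC
F3 | step 2 | racemic ethyl 2,2-dimethyl-6-methylidenecyclohex-3-ene-1-carboxylate | C=C1CC=CC(C)(C)C1C(=O)OCC
F4 | step 2 | racemic (2,2-dimethyl-6-methylidenecyclohex-3-en-1-yl)methanol | C=C1CC=CC(C)(C)C1CO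
F5 | step 2 | [(1R)-2,2-dimethyl-6-methylidenecyclohex-3-en-1-yl]methanol | C=C1CC=CC(C)(C)[C@@H]1CO
F6 | step 2 | [(1S)-2,2-dimethyl-6-methylidenecyclohex-3-en-1-yl]methyl acetate | C=C1CC=CC(C)(C)[C@H]1COC(C)=O
F7 | step 9 | 1-[(3aR,6R,7aR)-3a-methyl-2,2-dioxohexahydro-1,3,2-benzodioxathiol-6-yl]ethan-1-one | CC(=O)[C@@H]1CC[C@@]2(C)OS(=O)(=O)O[C@@H]2C1
F8 | step 9 | lithium (1R,2S,4R)-4-acetyl-2-bromo-1-methylcyclohexyl sulfate | CC(=O)[C@@H]1CC[C@@](C)(OS(=O)(=O)[O-])[C@@H](Br)C1.[Li+]
F9 | step 9 | 1-[(1R,3S,4R)-3-bromo-4-hydroxy-4-methylcyclohexyl]ethan-1-one | CC(=O)[C@@H]1CC[C@@](C)(O)[C@@H](Br)C1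
F10 | step 12 | (1R,2S,4S)-2-bromo-4-[(2E,4S)-4-hydroxy-4-[(1R)-2,2-dimethyl-6-methylidenecyclohex-3-en-1-yl]but-2-en-2-yl]-1-methylcyclohexan-1-ol | C=C1CC=CC(C)(C)[C@@H]1[C@@H](O)/C=C(\C)[C@H]1CC[C@@](C)(O)[C@@H](Br)C1
F11 | step 12 | (2E)-3-[(1S,3S,4R)-3-bromo-4-hydroxy-4-methylcyclohexyl]-1-[(1R)-2,2-dimethyl-6-methylidenecyclohex-3-en-1-yl]but-2-en-1-one | C=C1CC=CC(C)(C)[C@@H]1C(=O)/C=C(\C)[C@H]1CC[C@@](C)(O)[C@@H](Br)C1
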